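Everything rests on making C7–C8 last. A C8 acyl radical adds to C7, the β-carbon of a preformed butenolide (lactone ring O–C6–C7=C11–C12), which closes the ten-membered carbocycle C1–C10; the C11 radical then ejects phenylthiyl from C13, so the C11=C13 methylene, the trans ring fusion and the C8 carbonyl appear in one operation. The step exploits the 1,4-relationship of the C8 oxygen and the C12 carbonyl through C7 and C11, which enolate polarity cannot assemble. The precursor is an acyclic (5R)-5-alkenyl-3-(phenylthiomethyl)butenolide whose (Z)-C4=C5 chain carries the C3 acetate, the C1–C10 epoxide and a C8 phenylselenoester.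

Key step: step 20

Remarks on the chemistry (assumptions):
- Germacrane numbering is used for all intermediates. The target is read as (1R,3S,4Z,6R,7R,8S,10R), with a trans 6,7-lactone fusion and the trans-epoxide that corresponds to an (E)-1(10)-alkene.
- The C1–C10 epoxide is carried through the ring closure as a spectator in place of a 1(10)-alkene. An acyl radical with a β,γ-double bond would lose CO to an allyl radical much faster than a ten-membered ring can close; the bond formed, the ring closed and the carbon skeleton are unchanged.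
- The sense of induction in both oxazaborolidine reductions is assumed to follow the usual model (alkenyl C4, respectively ring carbon C7, as the large substituent).
- (S)-But-3-ene-1,2-diol, 2-(bromomethyl)acrylic acid, the D-fructose-derived Shi ketone and N-(phenylselanyl)phthalimide are taken as catalogue chemicals.

Step 1
Reactants: 1 thiophenol; 2 2-(bromomethyl)prop-2-enoic acid
Product: 3 2-[(phenylsulfanyl)methyl]prop-2-enoic acid
Conditions: Et3N (2.1 equiv), CH2Cl2, 0 °C → rt; aq. HCl work-up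
Reagents that add atoms: none
Why: Thiolate substitution of the allylic bromide (SN2 or SN2', which give the same product) is fast, and the acrylate, present as its carboxylate, should not take up a second thiol.

Step 2
Reactants: 4 (S)-but-3-ene-1,2-diol
Product: 5 (S)-3,4-bis[(tert-butyldimethylsilyl)oxy]but-1-ene
Conditions: TBSCl, imidazole, DMF, rt
Reagents that add atoms: tert-butyldimethylsilyl chloride, CC(C)(C)[Si](C)(C)Cl
Why: Standard silyl ether formation protects both hydroxyls without touching the stereocentre that becomes C6.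

Step 3
Reactants: 5 (S)-3,4-bis[(tert-butyldimethylsilyl)oxy]but-1-ene
Product: 6 (S)-2-[(tert-butyldimethylsilyl)oxy]but-3-en-1-ol
Conditions: HF·pyridine, pyridine, THF, 0 °C
Reagents that add atoms: none
Why: Selective desilylation, since the unhindered primary silyl ether is cleaved by buffered HF much faster than the secondary allylic one.

Step 4
Reactants: 6 (S)-2-[(tert-butyldimethylsilyl)oxy]but-3-en-1-ol
Product: 7 (S)-2-[(tert-butyldimethylsilyl)oxy]but-3-enal
Conditions: Dess–Martin periodinane, pyridine, CH2Cl2, 0 °C; used crude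
Reagents that add atoms: none
Why: Dess–Martin oxidation is non-basic, so the α-silyloxy-β,γ-unsaturated aldehyde should form without epimerisation or migration of the alkene into conjugation, provided it is used at once.

Step 5
Reactants: 7 (S)-2-[(tert-butyldimethylsilyl)oxy]but-3-enal
Product: 8 (3S,4Z)-3-[(tert-butyldimethylsilyl)oxy]-5-iodohexa-1,4-diene
Conditions: Ph3P+Et I−, n-BuLi, THF; I2, −78 °C; NaN(SiMe3)2, −20 °C; then 7, −78 °C
Reagents that add atoms: ethyltriphenylphosphonium iodide, CC[P+](c1ccccc1)(c1ccccc1)c1ccccc1.[I-]; iodine, II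
Why: Stork–Zhao-type Wittig olefination with the α-iodo ylide Ph3P=C(I)CH3 is kinetically (Z)-selective, placing iodine cis to C6 and so fixing the C4=C5 geometry that later holds C3 cis to C6, while the weakly basic ylide at −78 °C should spare the α-stereocentre.

Step 6
Reactants: 9 but-3-yn-1-ol
Product: 10 4-[(4-methoxybenzyl)oxy]but-1-yne
Conditions: NaH, 4-methoxybenzyl chloride, Bu4NI (cat.), THF/DMF, 0 °C → rt
Reagents that add atoms: 4-methoxybenzyl chloride, COc1ccc(CCl)cc1
Why: Williamson etherification of the alkoxide, the alkyne C–H not being deprotonated by NaH under these conditions.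

Step 7
Reactants: 10 4-[(4-methoxybenzyl)oxy]but-1-yne; 11 oxirane
Product: 14 (E)-6-[(4-methoxybenzyl)oxy]-4-methylhex-3-en-1-ol, via alkenyldimethylalane 12 (not isolated), via lithium alkenylalanate 13 (not isolated)
Conditions: Me3Al, Cp2ZrCl2 (cat.), CH2Cl2, rt; n-BuLi, hexane/THF, −78 → 0 °C; oxirane, −78 °C → rt; aq. NH4Cl
Reagents that add atoms: trimethylaluminium, C[Al](C)C
Why: Negishi zirconium-catalysed carboalumination adds CH3 and Al syn across the alkyne with CH3 on the internal carbon, which fixes the (E)-C1=C10 geometry, and the derived butyl alanate opens oxirane to append C2 and C3 with retention of that geometry.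

Step 8
Reactants: 14 (E)-6-[(4-methoxybenzyl)oxy]-4-methylhex-3-en-1-ol
Product: 15 (E)-6-[(4-methoxybenzyl)oxy]-4-methylhex-3-enal
Conditions: Dess–Martin periodinane, pyridine, CH2Cl2, 0 °C; used crude
Reagents that add atoms: none
Why: Buffered Dess–Martin oxidation should give the β,γ-unsaturated aldehyde without isomerisation to the conjugated enal when the product is used immediately.

Step 9
Reactants: 8 (3S,4Z)-3-[(tert-butyldimethylsilyl)oxy]-5-iodohexa-1,4-diene; 15 (E)-6-[(4-methoxybenzyl)oxy]-4-methylhex-3-enal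
Product: 16 (3S,4Z,8E)-3-[(tert-butyldimethylsilyl)oxy]-11-[(4-methoxybenzyl)oxy]-5,9-dimethylundeca-1,4,8-trien-6-ol (both C6 epimers; C6 is germacrane C3)
Conditions: CrCl2, NiCl2 (cat.), DMSO/DMF, rt
Reagents that add atoms: none
Why: Nozaki–Hiyama–Kishi coupling, in which the alkenylchromium formed through nickel catalysis adds to the enolisable aldehyde under non-basic conditions with retention of the (Z) geometry; the new carbinol forms as a mixture that the next oxidation erases.

Step 10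
Reactants: 16 (3S,4Z,8E)-3-[(tert-butyldimethylsilyl)oxy]-11-[(4-methoxybenzyl)oxy]-5,9-dimethylundeca-1,4,8-trien-6-ol
Product: 17 (3S,4Z,8E)-3-[(tert-butyldimethylsilyl)oxy]-11-[(4-methoxybenzyl)oxy]-5,9-dimethylundeca-1,4,8-trien-6-one
Conditions: Dess–Martin periodinane, pyridine, CH2Cl2, 0 °C
Reagents that add atoms: none
Why: Dess–Martin oxidation of the allylic alcohol to the enone under neutral conditions, which should leave the skipped C1=C10 alkene and the (Z)-enone geometry unchanged.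

Step 11
Reactants: 17 (3S,4Z,8E)-3-[(tert-butyldimethylsilyl)oxy]-11-[(4-methoxybenzyl)oxy]-5,9-dimethylundeca-1,4,8-trien-6-one
Product: 18 (3S,4Z,6S,8E)-3-[(tert-butyldimethylsilyl)oxy]-11-[(4-methoxybenzyl)oxy]-5,9-dimethylundeca-1,4,8-trien-6-ol
Conditions: (R)-2-methyl-CBS-oxazaborolidine (cat.), catecholborane, toluene, −78 °C
Reagents that add atoms: none
Why: Corey–Bakshi–Shibata reduction with catecholborane, which does not hydroborate the alkenes; with the α-methylalkenyl group as the large and the CH2 group as the small substituent, the (R)-catalyst should deliver hydride to the face that gives the (S)-carbinol (germacrane C3).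

Step 12
Reactants: 18 (3S,4Z,6S,8E)-3-[(tert-butyldimethylsilyl)oxy]-11-[(4-methoxybenzyl)oxy]-5,9-dimethylundeca-1,4,8-trien-6-ol
Product: 19 (3S,4Z,6S,8E)-3-[(tert-butyldimethylsilyl)oxy]-11-[(4-methoxybenzyl)oxy]-5,9-dimethylundeca-1,4,8-trien-6-yl acetate
Conditions: Ac2O, pyridine, DMAP (cat.), CH2Cl2, 0 °C → rt
Reagents that add atoms: acetic anhydride, CC(=O)OC(C)=O
Why: DMAP-catalysed acetylation of the secondary allylic alcohol proceeds with retention at the carbinol carbon.

Step 13
Reactants: 19 (3S,4Z,6S,8E)-3-[(tert-butyldimethylsilyl)oxy]-11-[(4-methoxybenzyl)oxy]-5,9-dimethylundeca-1,4,8-trien-6-yl acetate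
Product: 20 (3S,4Z,6S,8R,9R)-3-[(tert-butyldimethylsilyl)oxy]-8,9-epoxy-11-[(4-methoxybenzyl)oxy]-5,9-dimethylundeca-1,4-dien-6-yl acetate
Conditions: D-fructose-derived Shi ketone (1,2:4,5-di-O-isopropylidene-β-D-erythro-2,3-hexodiulo-2,6-pyranose, cat.), Oxone (2KHSO5·KHSO4·K2SO4), K2CO3, Bu4NHSO4 (cat.), MeCN/CH2(OMe)2/aq. Na2B4O7 buffer, 0 °C
Reagents that add atoms: potassium peroxymonosulfate (active component of Oxone), [K+].[O-]S(=O)(=O)OO
Why: Shi asymmetric epoxidation, in which the chiral dioxirane attacks the electron-rich (E)-trisubstituted C1=C10 alkene through the spiro transition state that, for this catalyst enantiomer, gives the (R,R)-epoxide, while the C4=C5 alkene (flanked by two allylic oxygens) and the vinyl group react far more slowly; the epoxide is set here because no sulfur or selenium is yet present.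

Step 14
Reactants: 20 (3S,4Z,6S,8R,9R)-3-[(tert-butyldimethylsilyl)oxy]-8,9-epoxy-11-[(4-methoxybenzyl)oxy]-5,9-dimethylundeca-1,4-dien-6-yl acetate
Product: 21 (3S,4Z,6S,8R,9R)-8,9-epoxy-3-hydroxy-11-[(4-methoxybenzyl)oxy]-5,9-dimethylundeca-1,4-dien-6-yl acetate
Conditions: Bu4NF, AcOH (1:1), THF, 0 °C → rt
Reagents that add atoms: none
Why: Fluoride cleavage of the silyl ether, buffered with AcOH so that neither acetyl migration from O3 to O6 nor opening of the epoxide should occur.

Step 15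
Reactants: 21 (3S,4Z,6S,8R,9R)-8,9-epoxy-3-hydroxy-11-[(4-methoxybenzyl)oxy]-5,9-dimethylundeca-1,4-dien-6-yl acetate; 3 2-[(phenylsulfanyl)methyl]prop-2-enoic acid
Product: 22 (3S,4Z,6S,8R,9R)-6-acetoxy-8,9-epoxy-11-[(4-methoxybenzyl)oxy]-5,9-dimethylundeca-1,4-dien-3-yl 2-[(phenylsulfanyl)methyl]prop-2-enoate
Conditions: EDC·HCl, DMAP (cat.), CH2Cl2, 0 °C → rt
Reagents that add atoms: none
Why: Steglich esterification of the secondary alcohol with retention at C6, the phenylthio group being too poor a leaving group for DMAP to displace.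

Step 16
Reactants: 22 (3S,4Z,6S,8R,9R)-6-acetoxy-8,9-epoxy-11-[(4-methoxybenzyl)oxy]-5,9-dimethylundeca-1,4-dien-3-yl 2-[(phenylsulfanyl)methyl]prop-2-enoate
Product: 23 (5R)-5-[(1Z,3S)-3-acetoxy-4-{(2R,3R)-3-[2-(4-methoxybenzyloxy)ethyl]-3-methyloxiran-2-yl}-2-methylbut-1-en-1-yl]-3-[(phenylsulfanyl)methyl]furan-2(5H)-one
Conditions: second-generation Hoveyda–Grubbs catalyst (cat.), toluene, 80 °C
Reagents that add atoms: none
Why: Ring-closing metathesis between the vinyl group and the 1,1-disubstituted acrylate closes the butenolide with loss of ethene; the trisubstituted C4=C5 alkene cannot compete, allyl sulfides are good metathesis substrates, and C6 is not touched.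

Step 17
Reactants: 23 (5R)-5-[(1Z,3S)-3-acetoxy-4-{(2R,3R)-3-[2-(4-methoxybenzyloxy)ethyl]-3-methyloxiran-2-yl}-2-methylbut-1-en-1-yl]-3-[(phenylsulfanyl)methyl]furan-2(5H)-one
Product: 24 (5R)-5-[(1Z,3S)-3-acetoxy-4-{(2R,3R)-3-(2-hydroxyethyl)-3-methyloxiran-2-yl}-2-methylbut-1-en-1-yl]-3-[(phenylsulfanyl)methyl]furan-2(5H)-one
Conditions: DDQ, CH2Cl2/pH 7 buffer, 0 °C
Reagents that add atoms: none
Why: Oxidative cleavage of the 4-methoxybenzyl ether with DDQ under neutral biphasic conditions, which the epoxide, acetate, base-sensitive butenolide and aryl sulfide should all tolerate.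

Step 18
Reactants: 24 (5R)-5-[(1Z,3S)-3-acetoxy-4-{(2R,3R)-3-(2-hydroxyethyl)-3-methyloxiran-2-yl}-2-methylbut-1-en-1-yl]-3-[(phenylsulfanyl)methyl]furan-2(5H)-one
Product: 26 (5R)-5-[(1Z,3S)-3-acetoxy-4-{(2R,3R)-3-(carboxymethyl)-3-methyloxiran-2-yl}-2-methylbut-1-en-1-yl]-3-[(phenylsulfanyl)methyl]furan-2(5H)-one, via epoxy aldehyde 25 (not isolated)
Conditions: TEMPO (cat.), PhI(OAc)2, MeCN/H2O, 0 °C → rt
Reagents that add atoms: water, O
Why: Oxoammonium (TEMPO/PhI(OAc)2) oxidation takes the primary alcohol through the aldehyde hydrate to the acid under mild, slightly acidic conditions that are known to spare aryl thioethers (as in thioglycoside oxidations) and that should not trigger β-elimination of the β,γ-epoxy carbonyl unit.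

Step 19
Reactants: 26 (5R)-5-[(1Z,3S)-3-acetoxy-4-{(2R,3R)-3-(carboxymethyl)-3-methyloxiran-2-yl}-2-methylbut-1-en-1-yl]-3-[(phenylsulfanyl)methyl]furan-2(5H)-one
Product: 27 (5R)-5-[(1Z,3S)-3-acetoxy-2-methyl-4-{(2R,3R)-3-methyl-3-[2-oxo-2-(phenylselanyl)ethyl]oxiran-2-yl}but-1-en-1-yl]-3-[(phenylsulfanyl)methyl]furan-2(5H)-one
Conditions: N-(phenylselanyl)phthalimide, Bu3P, CH2Cl2, −30 → 0 °C (phosphine added last)
Reagents that add atoms: N-(phenylselanyl)phthalimide, O=C1N([Se]c2ccccc2)C(=O)c2ccccc12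
Why: Phosphine-mediated selenoesterification, in which the acyloxyphosphonium ion is captured by phenylselenolate under near-neutral conditions, so that neither the acidic C6–H of the butenolide nor the β,γ-epoxy acyl unit meets base.

Step 20
Reactants: 27 (5R)-5-[(1Z,3S)-3-acetoxy-2-methyl-4-{(2R,3R)-3-methyl-3-[2-oxo-2-(phenylselanyl)ethyl]oxiran-2-yl}but-1-en-1-yl]-3-[(phenylsulfanyl)methyl]furan-2(5H)-one
Product: 28 (1R,3S,4Z,6R,7S,10R)-3-acetoxy-1,10-epoxy-8-oxogermacra-4,11(13)-dien-12,6-olide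
Conditions: (Bu3Sn)2 (1.5 equiv), hν (sunlamp, Pyrex), degassed C6H6 (2 mM), 25 °C
Reagents that add atoms: none
Why: Proposed new method: Bu3Sn• from photolysed (Bu3Sn)2 abstracts PhSe from the selenoester, the nucleophilic C8 acyl radical adds to C7 (the electron-poor β-carbon of the butenolide), and the C11 radical so formed expels PhS• by β-scission of the C13–S bond, which unveils the C11=C13 methylene and hands the chain back to (Bu3Sn)2; the closest known reaction types are acyl-radical macrocyclisations of selenoesters onto enones and acrylates and radical addition–fragmentation (allyl transfer) of allyl sulfides, which have not been combined on a butenolide acceptor. The ten-membered ring closes in the 10-exo-trig mode (C7 becomes a ring atom, C11 stays outside). The new stereocentre C7 is controlled by C6: C8 is expected to bond to the butenolide face anti to the C6–C5 bond, as radicals do on γ-substituted butenolides, giving the trans-fused (6R,7S) lactone, an approach that the (Z)-C4=C5 alkene and the trans-epoxide in the nine-atom tether can accommodate. The step needs addition at C7 to outrun loss of CO, hydrogen capture and attack on C4=C5: the epoxide makes C9 an ordinary primary carbon so that decarbonylation would give an unstabilised radical and is slow at 25 °C, the hydride- and thiol-free medium offers no hydrogen donor (and no thiol to add to the new methylene lactone), and polarity matching directs the acyl radical to the enoate and not to the oxygen-flanked C4=C5 alkene.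

Step 21
Reactants: 28 (1R,3S,4Z,6R,7S,10R)-3-acetoxy-1,10-epoxy-8-oxogermacra-4,11(13)-dien-12,6-olide
Product: 29 (1R,3S,4Z,6R,7R,8S,10R)-3-acetoxy-1,10-epoxy-8-hydroxygermacra-4,11(13)-dien-12,6-olide
Conditions: (R)-2-methyl-CBS-oxazaborolidine (0.3 equiv), catecholborane, toluene/CH2Cl2, −78 → −40 °C; pH 7 buffer work-up
Reagents that add atoms: none
Why: Corey–Bakshi–Shibata reduction with catecholborane at low temperature reduces the ketone in preference to the α-methylene lactone; with C7 as the large and C9 as the small substituent the (R)-catalyst should give the (8S)-alcohol, and the base-free medium avoids epimerisation at C7 and migration of the exocyclic alkene.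

Step 22
Reactants: 29 (1R,3S,4Z,6R,7R,8S,10R)-3-acetoxy-1,10-epoxy-8-hydroxygermacra-4,11(13)-dien-12,6-olide
Product: 30 (1R,3S,4Z,6R,7R,8S,10R)-3-acetoxy-1,10-epoxy-8-(3-methylbutanoyloxy)germacra-4,11(13)-dien-12,6-olide (CNP0157657.1)
Conditions: isovaleric anhydride, DMAP (cat.), Et3N, CH2Cl2, 0 °C → rt
Reagents that add atoms: 3-methylbutanoic anhydride, CC(C)CC(=O)OC(=O)CC(C)C
Why: DMAP-catalysed acylation of the C8 alcohol with retention gives the isovalerate, and fast esterification should leave no time for translactonisation onto O8.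

Compound list
1 | thiophenol | Sc1ccccc1 | starting material
2 | 2-(bromomethyl)prop-2-enoic acid | C=C(CBr)C(=O)O | starting material
3 | 2-[(phenylsulfanyl)methyl]prop-2-enoic acid | C=C(CSc1ccccc1)C(=O)O | intermediate
4 | (S)-but-3-ene-1,2-diol | C=C[C@H](O)CO | starting material
5 | (S)-3,4-bis[(tert-butyldimethylsilyl)oxy]but-1-ene | C=C[C@H](O[Si](C)(C)C(C)(C)C)CO[Si](C)(C)C(C)(C)C | intermediate
6 | (S)-2-[(tert-butyldimethylsilyl)oxy]but-3-en-1-ol | C=C[C@H](O[Si](C)(C)C(C)(C)C)CO | intermediate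
7 | (S)-2-[(tert-butyldimethylsilyl)oxy]but-3-enal | C=C[C@H](O[Si](C)(C)C(C)(C)C)C=O | intermediate
8 | (3S,4Z)-3-[(tert-butyldimethylsilyl)oxy]-5-iodohexa-1,4-diene | C=C[C@H](O[Si](C)(C)C(C)(C)C)/C=C(/C)I | intermediate
9 | but-3-yn-1-ol | C#CCCO | starting material
10 | 4-[(4-methoxybenzyl)oxy]but-1-yne | C#CCCOCc1ccc(OC)cc1 | intermediate
11 | oxirane | C1CO1 | starting material
12 | dimethyl[(1E)-4-[(4-methoxybenzyl)oxy]-2-methylbut-1-en-1-yl]alane | C[Al](C)/C=C(\C)CCOCc1ccc(OC)cc1 | intermediate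
13 | lithium butyl(dimethyl)[(1E)-4-[(4-methoxybenzyl)oxy]-2-methylbut-1-en-1-yl]aluminate | [Li+].CCCC[Al-](C)(C)/C=C(\C)CCOCc1ccc(OC)cc1 | intermediate
14 | (E)-6-[(4-methoxybenzyl)oxy]-4-methylhex-3-en-1-ol | OCC/C=C(\C)CCOCc1ccc(OC)cc1 | intermediate
15 | (E)-6-[(4-methoxybenzyl)oxy]-4-methylhex-3-enal | O=CC/C=C(\C)CCOCc1ccc(OC)cc1 | intermediate
16 | (3S,4Z,8E)-3-[(tert-butyldimethylsilyl)oxy]-11-[(4-methoxybenzyl)oxy]-5,9-dimethylundeca-1,4,8-trien-6-ol (C6 epimers) | C=C[C@H](O[Si](C)(C)C(C)(C)C)/C=C(/C)C(O)C/C=C(\C)CCOCc1ccc(OC)cc1 | intermediate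
17 | (3S,4Z,8E)-3-[(tert-butyldimethylsilyl)oxy]-11-[(4-methoxybenzyl)oxy]-5,9-dimethylundeca-1,4,8-trien-6-one | C=C[C@H](O[Si](C)(C)C(C)(C)C)/C=C(/C)C(=O)C/C=C(\C)CCOCc1ccc(OC)cc1 | intermediate
18 | (3S,4Z,6S,8E)-3-[(tert-butyldimethylsilyl)oxy]-11-[(4-methoxybenzyl)oxy]-5,9-dimethylundeca-1,4,8-trien-6-ol | C=C[C@H](O[Si](C)(C)C(C)(C)C)/C=C(/C)[C@@H](O)C/C=C(\C)CCOCc1ccc(OC)cc1 | intermediate
19 | (3S,4Z,6S,8E)-3-[(tert-butyldimethylsilyl)oxy]-11-[(4-methoxybenzyl)oxy]-5,9-dimethylundeca-1,4,8-trien-6-yl acetate | C=C[C@H](O[Si](C)(C)C(C)(C)C)/C=C(/C)[C@@H](OC(C)=O)C/C=C(\C)CCOCc1ccc(OC)cc1 | intermediate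
20 | (3S,4Z,6S,8R,9R)-3-[(tert-butyldimethylsilyl)oxy]-8,9-epoxy-11-[(4-methoxybenzyl)oxy]-5,9-dimethylundeca-1,4-dien-6-yl acetate | C=C[C@H](O[Si](C)(C)C(C)(C)C)/C=C(/C)[C@@H](OC(C)=O)C[C@H]1O[C@]1(C)CCOCc1ccc(OC)cc1 | intermediate
21 | (3S,4Z,6S,8R,9R)-8,9-epoxy-3-hydroxy-11-[(4-methoxybenzyl)oxy]-5,9-dimethylundeca-1,4-dien-6-yl acetate | C=C[C@H](O)/C=C(/C)[C@@H](OC(C)=O)C[C@H]1O[C@]1(C)CCOCc1ccc(OC)cc1 | intermediate
22 | (3S,4Z,6S,8R,9R)-6-acetoxy-8,9-epoxy-11-[(4-methoxybenzyl)oxy]-5,9-dimethylundeca-1,4-dien-3-yl 2-[(phenylsulfanyl)methyl]prop-2-enoate | C=C[C@H](OC(=O)C(=C)CSc1ccccc1)/C=C(/C)[C@@H](OC(C)=O)C[C@H]1O[C@]1(C)CCOCc1ccc(OC)cc1 | intermediate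
23 | (5R)-5-[(1Z,3S)-3-acetoxy-4-{(2R,3R)-3-[2-(4-methoxybenzyloxy)ethyl]-3-methyloxiran-2-yl}-2-methylbut-1-en-1-yl]-3-[(phenylsulfanyl)methyl]furan-2(5H)-one | O=C1C(CSc2ccccc2)=C[C@H](O1)/C=C(/C)[C@@H](OC(C)=O)C[C@H]3O[C@]3(C)CCOCc4ccc(OC)cc4 | intermediate
24 | (5R)-5-[(1Z,3S)-3-acetoxy-4-{(2R,3R)-3-(2-hydroxyethyl)-3-methyloxiran-2-yl}-2-methylbut-1-en-1-yl]-3-[(phenylsulfanyl)methyl]furan-2(5H)-one | O=C1C(CSc2ccccc2)=C[C@H](O1)/C=C(/C)[C@@H](OC(C)=O)C[C@H]3O[C@]3(C)CCO | intermediate
25 | (5R)-5-[(1Z,3S)-3-acetoxy-2-methyl-4-{(2R,3R)-3-methyl-3-(2-oxoethyl)oxiran-2-yl}but-1-en-1-yl]-3-[(phenylsulfanyl)methyl]furan-2(5H)-one | O=C1C(CSc2ccccc2)=C[C@H](O1)/C=C(/C)[C@@H](OC(C)=O)C[C@H]3O[C@]3(C)CC=O | intermediate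
26 | (5R)-5-[(1Z,3S)-3-acetoxy-4-{(2R,3R)-3-(carboxymethyl)-3-methyloxiran-2-yl}-2-methylbut-1-en-1-yl]-3-[(phenylsulfanyl)methyl]furan-2(5H)-one | O=C1C(CSc2ccccc2)=C[C@H](O1)/C=C(/C)[C@@H](OC(C)=O)C[C@H]3O[C@]3(C)CC(=O)O | intermediate
27 | (5R)-5-[(1Z,3S)-3-acetoxy-2-methyl-4-{(2R,3R)-3-methyl-3-[2-oxo-2-(phenylselanyl)ethyl]oxiran-2-yl}but-1-en-1-yl]-3-[(phenylsulfanyl)methyl]furan-2(5H)-one (key-step precursor) | O=C1C(CSc2ccccc2)=C[C@H](O1)/C=C(/C)[C@@H](OC(C)=O)C[C@H]3O[C@]3(C)CC(=O)[Se]c4ccccc4 | intermediate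
28 | (1R,3S,4Z,6R,7S,10R)-3-acetoxy-1,10-epoxy-8-oxogermacra-4,11(13)-dien-12,6-olide (key-step product) | C=C1C(=O)O[C@@H]2/C=C(/C)[C@@H](OC(C)=O)C[C@H]3O[C@]3(C)CC(=O)[C@@H]12 | intermediate
29 | (1R,3S,4Z,6R,7R,8S,10R)-3-acetoxy-1,10-epoxy-8-hydroxygermacra-4,11(13)-dien-12,6-olide | C=C1C(=O)O[C@@H]2/C=C(/C)[C@@H](OC(C)=O)C[C@H]3O[C@]3(C)C[C@H](O)[C@@H]12 | intermediate
30 | (1R,3S,4Z,6R,7R,8S,10R)-3-acetoxy-1,10-epoxy-8-(3-methylbutanoyloxy)germacra-4,11(13)-dien-12,6-olide (CNP0157657.1) | C=C1C(=O)O[C@@H]2/C=C(/C)[C@@H](OC(C)=O)C[C@H]3O[C@]3(C)C[C@H](OC(=O)CC(C)C)[C@@H]12 | target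

Total step count: 22. Longest linear sequence: 18 steps (steps 2–5, then 9–22, from diol 4).

Steps most likely to fail

Step 20 (proposed new method). The acyl radical may be lost to decarbonylation or oligomerisation before the slow ten-membered closure, may attack C4=C5, or may bond to the C7 face syn to C5. The fallback makes the same C7–C8 bond with reversed polarity by known chemistry, sets out from alcohol 21 and acid 2, and returns at 29. Esterification of 21 with 2 (DCC, catalytic DMAP, CH2Cl2, −20 °C) would give (3S,4Z,6S,8R,9R)-6-acetoxy-8,9-epoxy-11-[(4-methoxybenzyl)oxy]-5,9-dimethylundeca-1,4-dien-3-yl 2-(bromomethyl)prop-2-enoate F1. Ring-closing metathesis as in step 16 would give the 3-(bromomethyl)butenolide F2, DDQ the primary alcohol F3, and Dess–Martin oxidation the epoxy aldehyde F4, used crude. Treatment with CrCl2 in THF/DMF at high dilution (intramolecular Nozaki–Hiyama, Barbier-type allylation) would turn the allylic bromide into an allylchromium that attacks the C8 aldehyde through C7, anti to the C6 substituent. This closes the ten-membered ring and delivers the α-methylene lactone and the C8 carbinol 29 in one step. Should the C8 epimer form, it would be esterified with inversion as described for step 21.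

Step 21. Hydride delivery may be dictated by the conformation of the ten-membered ring and not by the catalyst, giving the C8 epimer, or the borane may reduce the methylene lactone in conjugate fashion. The fallback sets out from ketone 28 and returns at target 30. Substrate-controlled Luche reduction (NaBH4, CeCl3·7H2O, MeOH/THF, −78 °C) would give whichever alcohol the ring prefers. If that is (1R,3S,4Z,6R,7R,8R,10R)-3-acetoxy-1,10-epoxy-8-hydroxygermacra-4,11(13)-dien-12,6-olide F5, Mitsunobu esterification with isovaleric acid (PPh3, DIAD, toluene, 0 °C) would install the ester with inversion and give 30 directly.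

Step 5. The (Z) selectivity of the iodo-olefination may erode, or the α-silyloxy aldehyde may epimerise or slip into conjugation under the ylide conditions. The fallback builds the (Z)-iodoalkene by trans-hydroalumination of an alkyne, sets out from aldehyde 7 and returns at 8. Corey–Fuchs dibromo-olefination (CBr4, PPh3, CH2Cl2, 0 °C) would give (S)-tert-butyl[(1,1-dibromopenta-1,4-dien-3-yl)oxy]dimethylsilane F6. n-BuLi (2 equiv, −78 °C) followed by MeI would give (S)-tert-butyl(hex-1-en-4-yn-3-yloxy)dimethylsilane F7, and Bu4NF would give (S)-hex-1-en-4-yn-3-ol F8. Alkoxide-directed trans-hydroalumination with NaAlH2(OCH2CH2OCH3)2 followed by I2 would give (3S,4Z)-5-iodohexa-1,4-dien-3-ol F9, with iodine on the distal carbon cis to the carbinol. Silylation (TBSCl, imidazole) would return 8.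

Further compounds
F1 | step 20 | (3S,4Z,6S,8R,9R)-6-acetoxy-8,9-epoxy-11-[(4-methoxybenzyl)oxy]-5,9-dimethylundeca-1,4-dien-3-yl 2-(bromomethyl)prop-2-enoate | C=C[C@H](OC(=O)C(=C)CBr)/C=C(/C)[C@@H](OC(C)=O)C[C@H]1O[C@]1(C)CCOCc1ccc(OC)cc1
F2 | step 20 | (5R)-5-[(1Z,3S)-3-acetoxy-4-{(2R,3R)-3-[2-(4-methoxybenzyloxy)ethyl]-3-methyloxiran-2-yl}-2-methylbut-1-en-1-yl]-3-(bromomethyl)furan-2(5H)-one | O=C1C(CBr)=C[C@H](O1)/C=C(/C)[C@@H](OC(C)=O)C[C@H]2O[C@]2(C)CCOCc3ccc(OC)cc3
F3 | step 20 | (5R)-5-[(1Z,3S)-3-acetoxy-4-{(2R,3R)-3-(2-hydroxyethyl)-3-methyloxiran-2-yl}-2-methylbut-1-en-1-yl]-3-(bromomethyl)furan-2(5H)-one | O=C1C(CBr)=C[C@H](O1)/C=C(/C)[C@@H](OC(C)=O)C[C@H]2O[C@]2(C)CCO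
F4 | step 20 | (5R)-5-[(1Z,3S)-3-acetoxy-2-methyl-4-{(2R,3R)-3-methyl-3-(2-oxoethyl)oxiran-2-yl}but-1-en-1-yl]-3-(bromomethyl)furan-2(5H)-one | O=C1C(CBr)=C[C@H](O1)/C=C(/C)[C@@H](OC(C)=O)C[C@H]2O[C@]2(C)CC=O
F5 | step 21 | (1R,3S,4Z,6R,7R,8R,10R)-3-acetoxy-1,10-epoxy-8-hydroxygermacra-4,11(13)-dien-12,6-olide | C=C1C(=O)O[C@@H]2/C=C(/C)[C@@H](OC(C)=O)C[C@H]3O[C@]3(C)C[C@@H](O)[C@@H]12
F6 | step 5 | (S)-tert-butyl[(1,1-dibromopenta-1,4-dien-3-yl)oxy]dimethylsilane | C=C[C@H](O[Si](C)(C)C(C)(C)C)C=C(Br)Br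
F7 | step 5 | (S)-tert-butyl(hex-1-en-4-yn-3-yloxy)dimethylsilane | C=C[C@H](O[Si](C)(C)C(C)(C)C)C#CC
F8 | step 5 | (S)-hex-1-en-4-yn-3-ol | C=C[C@H](O)C#CC
F9 | step 5 | (3S,4Z)-5-iodohexa-1,4-dien-3-ol | C=C[C@H](O)/C=C(/C)I
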